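The flask is charged with 13 mM of substrate and 13.7 mM of reagent, so substrate is the smaller charge and the limiting reagent. Its balance is a subtraction: substrate lost, less target found, went elsewhere or still waits on the way. The decision for the next run is whether to change the free catalyst charge, and no earlier run varies it.

| setting | epsilon | gamma | theta | flask |
|---|---|---|---|---|
| substrate | 6.5 mM | 26 mM | 13 mM | 13 mM |
| reagent | 13.7 mM | 13.7 mM | 6.8 mM | 13.7 mM |
| free catalyst | 0.18 mM | 0.18 mM | 0.18 mM | 0.18 mM |
| remark | run made earlier | run made earlier | run made earlier |  |

| run | time / d | target / % | substrate / % |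
|---|---|---|---|
| epsilon | 2.08 | 13 | 14 |
| epsilon | 4.00 | 22 | 4 |
| epsilon | 6.00 | 25 | 1 |
| epsilon | 8.00 | 25 | 0 |
| epsilon | 10.0 | 25 | 0 |
| epsilon | 12.0 | 22 | 2 |
| gamma | 0.833 | 7 | 25 |
| gamma | 2.50 | 11 | 9 |
| gamma | 4.00 | 19 | 6 |
| gamma | 6.00 | 16 | 3 |
| gamma | 10.0 | 18 | 1 |
| gamma | 12.0 | 18 | 3 |
| theta | 1.04 | 5 | 36 |
| theta | 3.00 | 11 | 12 |
| theta | 6.00 | 16 | 1 |
| theta | 8.00 | 28 | 4 |
| theta | 12.0 | 27 | 3 |

(scatter of a reading: 2 percentage points)

1. apparent order in free catalyst when 10% of the substrate are converted (percent change of the rate of making target for one percent more free catalyst charged)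
2. factor on the rate of making target when 10% of the substrate are converted if free catalyst is charged twice over

- no earlier run changes the charge of free catalyst; that part of a forecast is a guess

The theta run has the flask's substrate charge, but 6.8 mM of reagent. At its first reading, 1.04 d, it shows 5% target against 64.0% substrate lost, and its last two readings average 27.5% target. The target share of lost substrate at the first reading, over that share at the end, is the lag ratio 0.276. It is a loose reading, given the scatter of 2 percentage points, but it stands below 1, so target trails the substrate lost and an unseen stage seems to lie between them.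

The rate asked about is taken at 10% conversion, earlier than that reading, and so inside the lag. This reckoning supposes that catalyst acts both in filling that stage and in emptying it. On that supposition the early rate of making target goes with the square of the free catalyst charge, so this reckoning estimates an order of 2 and a factor of 4 on doubling the charge. The choice is therefore to charge twice the free catalyst and leave substrate and reagent unchanged.

The forecast differs, with order 0.9 (0.4 to 1.2) and factor 1.87 (1.3 to 2.3), on the ground that “the simple expectation is a rate nearly proportional to catalyst”.

The flask gives order 1.8 and factor 3.23.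

    substrate + free catalyst → free catalyst + open intermediate (k = 61.0 M⁻¹ h⁻¹)
    free catalyst + open intermediate ⇌ catalyst intermediate (K = 1900 M⁻¹, k = 250 M⁻¹ h⁻¹)
    reagent + catalyst intermediate → free catalyst + target (k = 160 M⁻¹ h⁻¹)
    substrate + reagent → uncatalysed product (k = 2.00 M⁻¹ h⁻¹)
    2 substrate → self-condensation product (k = 1.50 M⁻¹ h⁻¹)

In this flask, the rate of making target at 0.937 d stands 6.5 times the rate at 10% conversion. The lag ratio of the flask at 1.00 d, from 5.01% target and 28.2% substrate left, is 0.316, beside the 0.276 read from the theta run. The gamma run, at 0.833 d, reads 0.503.

Readings and results were generated by integration for an exercise; noise was put on by code.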